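Q is what I watch, as a rate: the fraction of the L charged that becomes Q per minute, read from the runs so far at one charge of G.

in all of them: G 21.8 mM
- beta: L 15 mM; run made earlier
- gamma: L 34 mM; run made earlier
- flask: L 23 mM; time 40 min; volume of the second phase over the first 2.0

| run | time / min | Q / % | L / % |
|---|---|---|---|
| beta | 3.00 | 0 | 100.0 |
| beta | 8.00 | 0.9 | 98.9 |
| beta | 15.0 | 2.7 | 97.3 |
| beta | 40.0 | 6.5 | 93.6 |
| gamma | 10.0 | 1.3 | 98.7 |
| gamma | 20.0 | 2.9 | 96.7 |
| gamma | 30.0 | 4.4 | 95.7 |
| gamma | 40.0 | 5.2 | 95.0 |

(scatter of a reading: 0.3 percentage points)

- in the second phase: G; everything else is in the first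
- charges count per volume of the first phase; a concentration in a rate is the amount of a species over the volume of its own phase; every rate counts per litre of the first phase
- what may be going on: Z <-> G; L + Z <-> Q; Z + Q -> J; Z <-> X
- the earlier runs hold the two phases in the same ratio of volumes as the flask asked about

- Sunday's: doubling the amount of G, all else as stated
- Friday's: doubling the transfer coefficient of G, all else as stated

* Q at 40 min, in percent of the L charged
* the change that raises the amount of Q at 40 min, in percent of the L charged most ("none" if none brings more than 2 percentage points) (Sunday's / Friday's / none)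
* amount of Q at 40 min, in percent of the L charged, after Sunday's

In beta, Q reads 0 % at 3.00 min, a lag phase, and the rate then runs at 0.00257 min⁻¹ from 8.00 min to 15.0 min. Afterwards the readings give 0.00152 min⁻¹, a factor 0.591. L still stands at 93.6 % at the end, so this factor is smaller than the used L can account for.

At the larger L charge of gamma this fractional rate reads lower. The mean rate over the run is 0.00163 min⁻¹ in beta and 0.00130 min⁻¹ in gamma, a factor 0.798. So I reckon:

ln(5.2 % / 6.5 %) / ln(34 mM / 15 mM) = −0.273

That is the charge exponent, the power of the L charge that this mean rate follows at one charge of G and one time. Carrying beta to the flask gives: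

0.00163 min⁻¹ × (23 mM / 15 mM)^(−0.273) = 0.00145 min⁻¹

Over 40 min that makes 5.78 %.

The forecast says 5.8 %, picks Sunday's, and gives 11 % after it, holding that “Doubling G doubles Z throughout”. Neither run moved G, so that part is its judgement, not my reckoning.

The flask gives 5.77 %. Sunday's adds 5.1 percentage points, against 3.1 points for Friday's, and ends at 10.9 %.

    Z ⇌ G, rate k1*([Z] - [G]/K1) per volume of the first phase (partition coefficient = 0.600, kL = 0.0110 min⁻¹)
    L + Z ⇌ Q (K = 34.0 M⁻¹, k = 3.80 M⁻¹ min⁻¹)
    Z + Q → J (k = 0.600 M⁻¹ min⁻¹)
    Z ⇌ X (K = 2.00, k = 0.0920 min⁻¹)

Part of what holds Q down in the flask is Q falling back to L and Z, together with the pace at which G crosses over. Without the undoing the run reaches 13.8 %, and without the brake of the crossing's pace it reaches 13.0 %. The charge exponent's 5.78 % stands beside the flask's 5.77 %. Taken to the same flask with 92 mM of L, it gives 3.97 %, and that flask reads 3.63 %.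

The numbers in the tables are simulated with constants of no real substance; scatter was added.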